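**Retrosynthetic overview**

1. The strategy rests on the 1,2-dioxane ring O1–O2–C3–C4–C5–C6. The methine C6 carries O1 and lies β to the ester carbonyl (C6–CH2–CO2Me), and C3 is a ketone-level ketal carbon two CH2 groups away. A 4-substituted oxetan-2-one can therefore mask the acetic acid arm and make the C6–O bond a leaving group, while C3 stays a plain ketone.
2. Key disconnection: O2–C3 and O1–C6 both go back to one molecule of H2O2 and keto β-lactone 15. The only ring of the target closes in that step; the methyl ester and the axial methyl ketal follow (steps 10 and 11).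
3. 15 comes from γ-keto aldehyde 12 and ketene by catalytic asymmetric [2+2] cycloaddition, which sets C6 as R before the key step inverts it to S.
4. 12 comes from Weinreb amide 8 and an acetal Grignard reagent. 8 comes from hex-5-ynoic acid and dec-9-yn-1-ol by Sonogashira coupling with an (E)-iodoalkenol; the terminal alkyne is made only after the coupling, so no partner carries both an iodoalkene and a free alkyne.

Key step: step 9

Assumption: in the LiClO4/O-silyl-cinchona ketene–aldehyde cycloaddition the quinidine-derived catalyst is taken to attack the Si face of an unbranched aliphatic aldehyde and give the (4R)-lactone; if a model aldehyde shows the opposite sense, O-trimethylsilylquinine is used in step 8 and nothing else changes.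

**Route**

Step 1
Reactants: 1 hex-5-ynoic acid
Product: 2 N-methoxy-N-methylhex-5-ynamide
Conditions: MeNHOMe·HCl, N-(3-dimethylaminopropyl)-N′-ethylcarbodiimide hydrochloride (EDC·HCl), Et3N, 4-(dimethylamino)pyridine (cat.), CH2Cl2, 0 °C → rt
Reagents that add atoms: N,O-dimethylhydroxylamine hydrochloride, CNOC.Cl
Why: Carbodiimide-mediated amide coupling is a standard way to a Weinreb amide, and the terminal alkyne is inert to it.

Step 2
Reactants: 3 dec-9-yn-1-ol
Product: 5 (9E)-10-iododec-9-en-1-ol, via alkenylzirconocene 4 (not isolated)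
Conditions: Cp2Zr(H)Cl (2.3 equiv), THF, rt; then I2, THF, 0 °C; aq. Na2S2O3
Reagents that add atoms: iodine, II
Why: Hydrozirconation of a terminal alkyne is a syn, anti-Markovnikov addition (one equivalent of Cp2Zr(H)Cl is spent on the hydroxyl group as a zirconium alkoxide) and iodinolysis of the alkenyl–zirconium bond goes with retention, so the (E)-iodoalkene should form.

Step 3
Reactants: 2 N-methoxy-N-methylhex-5-ynamide; 5 (9E)-10-iododec-9-en-1-ol
Product: 6 (7E)-16-hydroxy-N-methoxy-N-methylhexadec-7-en-5-ynamide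
Conditions: PdCl2(PPh3)2 (3 mol %), CuI (6 mol %), Et3N, THF, rt, degassed
Reagents that add atoms: none
Why: Sonogashira coupling of a terminal alkyne with an (E)-iodoalkene keeps the alkene geometry, and because the iodoalkene has no terminal alkyne of its own at this stage only the cross-coupling can take place.

Step 4
Reactants: 6 (7E)-16-hydroxy-N-methoxy-N-methylhexadec-7-en-5-ynamide
Product: 7 (7E)-N-methoxy-N-methyl-16-oxohexadec-7-en-5-ynamide
Conditions: TEMPO (2,2,6,6-tetramethylpiperidin-1-oxyl, 10 mol %), PhI(OAc)2 (1.1 equiv), CH2Cl2, rt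
Reagents that add atoms: none
Why: The oxoammonium-mediated oxidation of a primary alcohol stops at the aldehyde and leaves the enyne and the amide alone.

Step 5
Reactants: 7 (7E)-N-methoxy-N-methyl-16-oxohexadec-7-en-5-ynamide
Product: 8 (7E)-N-methoxy-N-methylheptadec-7-ene-5,16-diynamide
Conditions: dimethyl (1-diazo-2-oxopropyl)phosphonate (1.3 equiv), K2CO3 (2 equiv), MeOH, 0 °C → rt
Reagents that add atoms: dimethyl (1-diazo-2-oxopropyl)phosphonate, CC(=O)C(=[N+]=[N-])P(=O)(OC)OC
Why: The Ohira–Bestmann variant of the Seyferth–Gilbert homologation turns an enolisable aldehyde into the terminal alkyne under K2CO3/MeOH, which the Weinreb amide and the enyne tolerate.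

Step 6
Reactants: 8 (7E)-N-methoxy-N-methylheptadec-7-ene-5,16-diynamide; 9 2-(2-bromoethyl)-1,3-dioxolane
Product: 11 (9E)-1-(1,3-dioxolan-2-yl)nonadec-9-ene-7,18-diyn-3-one, via acetal Grignard reagent 10 (not isolated)
Conditions: Mg, THF, 25–30 °C (9 → 10); then 8, THF, −10 → 0 °C (3 equiv of 10); pH 7 phosphate buffer
Reagents that add atoms: none
Why: In the Weinreb ketone synthesis a primary alkyl Grignard reagent adds once and the chelated adduct gives the ketone only on quench; the excess reagent covers the equivalent lost to the acidic alkyne C–H, and the alkynylmagnesium species so formed should not attack the chelate at 0 °C.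

Step 7
Reactants: 11 (9E)-1-(1,3-dioxolan-2-yl)nonadec-9-ene-7,18-diyn-3-one
Product: 12 (10E)-4-oxoicos-10-ene-8,19-diynal
Conditions: 1 M aq. HCl, THF, rt, under argon; used without storage
Reagents that add atoms: water, O
Why: Acid-catalysed hydrolysis of an aldehyde-derived 1,3-dioxolane is a standard acetal cleavage and is mild enough for the enyne, the terminal alkyne and the ketone.

Step 8
Reactants: 12 (10E)-4-oxoicos-10-ene-8,19-diynal; 13 acetyl chloride
Product: 15 (4R)-4-[(9E)-3-oxononadec-9-ene-7,18-diyn-1-yl]oxetan-2-one, via ketene 14 (not isolated)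
Conditions: O-trimethylsilylquinidine (10 mol %), LiClO4 (1 equiv), iPr2NEt (2.5 equiv), 13 added over 2 h, CH2Cl2/Et2O, −78 °C
Reagents that add atoms: none
Why: In this ketene–aldehyde [2+2] cycloaddition (acyl halide–aldehyde cyclocondensation) the alkaloid-bound acylammonium enolate adds to the lithium-activated aldehyde through a closed transition state and the aldolate lactonises, so the catalyst sets C4 of the lactone as R (see the assumption), while the less electrophilic ketone should not react.

Step 9
Reactants: 15 (4R)-4-[(9E)-3-oxononadec-9-ene-7,18-diyn-1-yl]oxetan-2-one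
Product: 17 2-[(3S,6R)-6-[(6E)-hexadec-6-ene-4,15-diyn-1-yl]-6-hydroxy-1,2-dioxan-3-yl]acetic acid (hemiketal carbon labile; favoured anomer drawn), via hydroperoxy hemiketal 16 (not isolated)
Conditions: anhydrous H2O2 (ca. 2 M in Et2O, 5 equiv), CH2Cl2/CF3CH2OH, 0 °C → rt, dark, no base; water wash, no reductive quench
Reagents that add atoms: hydrogen peroxide, OO
Why: Proposed new method: H2O2 adds reversibly to the C3 ketone of 15 to give hydroperoxy hemiketal 16 (O2–C3 bond), whose terminal OOH oxygen then attacks C6 of the strained lactone anti to the lactone oxygen, so that the alkyl C6–O bond breaks, the carboxylate leaves as the acetic acid arm and the O1–C6 bond closes the 1,2-dioxane; the closest known reactions are the alkyl–oxygen (SN2) openings of 4-alkyl β-lactones by azide, thiolates, sulfonamide anions or neutral water, which go with inversion, and the 6-exo alkylations of hydroperoxy ketals by epoxides or sulfonates. The single ring closes in a 6-exo-tet mode. C6 is set by SN2 inversion of the (4R)-lactone centre and should come out S, whereas the C3 hemiketal centre can equilibrate through the open hydroperoxy ketone and is fixed only in step 11. The selectivity needed is attack at the alkyl carbon C6 and not at the acyl carbon: the tether gives a six-membered transition state for C6 but would need an eight-membered one for the carbonyl carbon, and the neutral, cold medium keeps HOO−, the species that perhydrolyses lactones at the acyl carbon, at a negligible level. Ring strain and the carboxylate leaving group take the place of a sulfonate, so no β-sulfonyloxy ester is present that could eliminate to an enoate, and a direct SN2 attack of free H2O2 at C6 followed by hemiketal closure would lead to the same 17 with the same inversion.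

Step 10
Reactants: 17 2-[(3S,6R)-6-[(6E)-hexadec-6-ene-4,15-diyn-1-yl]-6-hydroxy-1,2-dioxan-3-yl]acetic acid
Product: 18 methyl 2-[(3S,6R)-6-[(6E)-hexadec-6-ene-4,15-diyn-1-yl]-6-hydroxy-1,2-dioxan-3-yl]acetate
Conditions: Me3SiCHN2 (hexanes solution, 1.2 equiv), toluene/MeOH, 0 °C
Reagents that add atoms: (trimethylsilyl)diazomethane, C[Si](C)(C)C=[N+]=[N-]
Why: Methylation of a carboxylic acid by Me3SiCHN2 in methanol is fast and neutral, so the peroxide, the hemiketal and the base-sensitive β-peroxy ester are not put at risk.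

Step 11
Reactants: 18 methyl 2-[(3S,6R)-6-[(6E)-hexadec-6-ene-4,15-diyn-1-yl]-6-hydroxy-1,2-dioxan-3-yl]acetate
Product: 19 methyl 2-[(3S,6R)-6-[(6E)-hexadec-6-ene-4,15-diyn-1-yl]-6-methoxy-1,2-dioxan-3-yl]acetate
Conditions: pyridinium p-toluenesulfonate (10 mol %), HC(OMe)3, MeOH, rt
Reagents that add atoms: methanol, CO
Why: Acid-catalysed exchange of a cyclic peroxy hemiketal with methanol is a reversible ketalisation through the peroxy-stabilised oxocarbenium ion, so under thermodynamic control the ketal carbon should settle as R, with the methoxy group axial (anomeric effect), both carbon chains equatorial and OMe cis to the CH2CO2Me arm as in the target.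

**Compound list**

1 | hex-5-ynoic acid | C#CCCCC(=O)O | starting material
2 | N-methoxy-N-methylhex-5-ynamide | C#CCCCC(=O)N(C)OC | intermediate
3 | dec-9-yn-1-ol | C#CCCCCCCCCO | starting material
4 | chlorobis(cyclopentadienyl)[(1E)-10-{[chlorobis(cyclopentadienyl)zirconio]oxy}dec-1-en-1-yl]zirconium | Cl[Zr](/C=C/CCCCCCCCO[Zr](Cl)(C1C=CC=C1)C1C=CC=C1)(C1C=CC=C1)C1C=CC=C1 | intermediate (not isolated)
5 | (9E)-10-iododec-9-en-1-ol | OCCCCCCCC/C=C/I | intermediate
6 | (7E)-16-hydroxy-N-methoxy-N-methylhexadec-7-en-5-ynamide | OCCCCCCCC/C=C/C#CCCCC(=O)N(C)OC | intermediate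
7 | (7E)-N-methoxy-N-methyl-16-oxohexadec-7-en-5-ynamide | O=CCCCCCCC/C=C/C#CCCCC(=O)N(C)OC | intermediate
8 | (7E)-N-methoxy-N-methylheptadec-7-ene-5,16-diynamide | C#CCCCCCCC/C=C/C#CCCCC(=O)N(C)OC | intermediate
9 | 2-(2-bromoethyl)-1,3-dioxolane | BrCCC1OCCO1 | starting material
10 | [2-(1,3-dioxolan-2-yl)ethyl]magnesium bromide | Br[Mg]CCC1OCCO1 | intermediate (not isolated)
11 | (9E)-1-(1,3-dioxolan-2-yl)nonadec-9-ene-7,18-diyn-3-one | C#CCCCCCCC/C=C/C#CCCCC(=O)CCC1OCCO1 | intermediate
12 | (10E)-4-oxoicos-10-ene-8,19-diynal | C#CCCCCCCC/C=C/C#CCCCC(=O)CCC=O | intermediate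
13 | acetyl chloride | CC(=O)Cl | starting material
14 | ketene (ethenone) | C=C=O | intermediate (not isolated)
15 | (4R)-4-[(9E)-3-oxononadec-9-ene-7,18-diyn-1-yl]oxetan-2-one | C#CCCCCCCC/C=C/C#CCCCC(=O)CC[C@@H]1CC(=O)O1 | intermediate
16 | (4R)-4-[(9E)-3-hydroperoxy-3-hydroxynonadec-9-ene-7,18-diyn-1-yl]oxetan-2-one (both epimers at the hemiketal carbon) | C#CCCCCCCC/C=C/C#CCCCC(O)(OO)CC[C@@H]1CC(=O)O1 | intermediate (not isolated)
17 | 2-[(3S,6R)-6-[(6E)-hexadec-6-ene-4,15-diyn-1-yl]-6-hydroxy-1,2-dioxan-3-yl]acetic acid | C#CCCCCCCC/C=C/C#CCCC[C@]1(O)CC[C@@H](CC(=O)O)OO1 | intermediate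
18 | methyl 2-[(3S,6R)-6-[(6E)-hexadec-6-ene-4,15-diyn-1-yl]-6-hydroxy-1,2-dioxan-3-yl]acetate | C#CCCCCCCC/C=C/C#CCCC[C@]1(O)CC[C@@H](CC(=O)OC)OO1 | intermediate
19 | methyl 2-[(3S,6R)-6-[(6E)-hexadec-6-ene-4,15-diyn-1-yl]-6-methoxy-1,2-dioxan-3-yl]acetate | C#CCCCCCCC/C=C/C#CCCC[C@]1(OC)CC[C@@H](CC(=O)OC)OO1 | target

**Step count**

Total steps: 11. Longest linear sequence: 10 steps (steps 2 to 11 from dec-9-yn-1-ol; equally steps 1 and 3 to 11 from hex-5-ynoic acid).

**Steps most likely to fail**

Step 9. The hydroperoxy hemiketal may displace too slowly at the secondary lactone carbon, so that peroxide attack at the acyl carbon (perhydrolysis with retention and no ring) or slow decomposition of the hydroperoxide takes over. The fallback sets out from 15 and comes back to the route at 19. It forms the same O1–C6 bond by the known base-mediated 6-exo displacement of a secondary methanesulfonate by a hydroperoxy ketal with inversion. The acid arm is first taken down to a protected primary alcohol, so that no β-sulfonyloxy ester is present.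
- 15 would be ketalised (HC(OMe)3, MeOH, pyridinium p-toluenesulfonate) to ketal lactone F1 and reduced with LiBH4, with retention at the carbinol carbon, to ketal diol F2.
- The primary hydroxyl would be silylated (tBuPh2SiCl, imidazole) to silyl ether F3 and the secondary one mesylated (MsCl, Et3N, −20 °C) to mesylate F4.
- Exchange of one methoxy group for OOH (ethereal H2O2, catalytic camphorsulfonic acid) should give methoxy hydroperoxide F5.
- KOtBu with 18-crown-6 in toluene should close silyloxyethyl dioxane F6 with inversion at the carbinol carbon (drawn as the ketal anomer that later acid equilibration favours).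
- Bu4NF would free dioxane alcohol F7, and oxidation (TEMPO, PhI(OAc)2, aqueous MeCN) would give methoxy dioxane acid F8.
- Me3SiCHN2 followed by the conditions of step 11 would give 19.

Step 8. The amine/LiClO4 system meets an aldehyde that also carries an enolisable, chelating γ-ketone, so aldol self-condensation, low conversion or poor facial selectivity may result. The fallback sets out from 12 and comes back at 15. A boron-mediated syn-aldol reaction (Evans aldol, auxiliary control) of 12 with (4S)-4-benzyl-3-(chloroacetyl)-1,3-oxazolidin-2-one (Bu2BOTf, Et3N, CH2Cl2, −78 °C) should give chloro aldol imide F9. Dechlorination with Zn dust in AcOH would give aldol imide F10, and LiOH/H2O2 in aqueous THF would cleave the auxiliary to hydroxy acid F11. Lactonisation by carboxyl activation (PhSO2Cl, pyridine, 0 °C) keeps the carbinol C–O bond and hence its R configuration, and returns 15.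

Step 7. Under the acid needed to cleave the dioxolane the freed γ-keto aldehyde may undergo intramolecular aldol condensation or cyclodehydration. The fallback sets out from 8 and comes back at 12, replacing steps 6 and 7 by a sequence that never uses acid. The Grignard reagent of (3-bromopropoxy)(tert-butyl)dimethylsilane would be added to 8 to give silyloxy ketone F12. Bu4NF buffered with AcOH would give hydroxy ketone F13, and Dess–Martin periodinane with NaHCO3 in CH2Cl2 would oxidise it to 12.

**Further compounds**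

F1 | step 9 | (4R)-4-[(9E)-3,3-dimethoxynonadec-9-ene-7,18-diyn-1-yl]oxetan-2-one | C#CCCCCCCC/C=C/C#CCCCC(OC)(OC)CC[C@@H]1CC(=O)O1
F2 | step 9 | (3R,12E)-6,6-dimethoxydocos-12-ene-10,21-diyne-1,3-diol | C#CCCCCCCC/C=C/C#CCCCC(OC)(OC)CC[C@@H](O)CCO
F3 | step 9 | (3R,12E)-1-[(tert-butyldiphenylsilyl)oxy]-6,6-dimethoxydocos-12-ene-10,21-diyn-3-ol | C#CCCCCCCC/C=C/C#CCCCC(OC)(OC)CC[C@@H](O)CCO[Si](c1ccccc1)(c1ccccc1)C(C)(C)C
F4 | step 9 | (3R,12E)-1-[(tert-butyldiphenylsilyl)oxy]-6,6-dimethoxydocos-12-ene-10,21-diyn-3-yl methanesulfonate | C#CCCCCCCC/C=C/C#CCCCC(OC)(OC)CC[C@@H](OS(C)(=O)=O)CCO[Si](c1ccccc1)(c1ccccc1)C(C)(C)C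
F5 | step 9 | (3R,12E)-1-[(tert-butyldiphenylsilyl)oxy]-6-hydroperoxy-6-methoxydocos-12-ene-10,21-diyn-3-yl methanesulfonate (both epimers at C6) | C#CCCCCCCC/C=C/C#CCCCC(OC)(OO)CC[C@@H](OS(C)(=O)=O)CCO[Si](c1ccccc1)(c1ccccc1)C(C)(C)C
F6 | step 9 | tert-butyl{2-[(3S,6R)-6-[(6E)-hexadec-6-ene-4,15-diyn-1-yl]-6-methoxy-1,2-dioxan-3-yl]ethoxy}diphenylsilane | C#CCCCCCCC/C=C/C#CCCC[C@]1(OC)CC[C@@H](CCO[Si](c2ccccc2)(c2ccccc2)C(C)(C)C)OO1
F7 | step 9 | 2-[(3S,6R)-6-[(6E)-hexadec-6-ene-4,15-diyn-1-yl]-6-methoxy-1,2-dioxan-3-yl]ethan-1-ol | C#CCCCCCCC/C=C/C#CCCC[C@]1(OC)CC[C@@H](CCO)OO1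
F8 | step 9 | 2-[(3S,6R)-6-[(6E)-hexadec-6-ene-4,15-diyn-1-yl]-6-methoxy-1,2-dioxan-3-yl]acetic acid | C#CCCCCCCC/C=C/C#CCCC[C@]1(OC)CC[C@@H](CC(=O)O)OO1
F9 | step 8 | (4S)-4-benzyl-3-[(2S,3R,12E)-2-chloro-3-hydroxy-6-oxodocos-12-ene-10,21-diynoyl]-1,3-oxazolidin-2-one | C#CCCCCCCC/C=C/C#CCCCC(=O)CC[C@@H](O)[C@H](Cl)C(=O)N1[C@@H](Cc2ccccc2)COC1=O
F10 | step 8 | (4S)-4-benzyl-3-[(3R,12E)-3-hydroxy-6-oxodocos-12-ene-10,21-diynoyl]-1,3-oxazolidin-2-one | C#CCCCCCCC/C=C/C#CCCCC(=O)CC[C@@H](O)CC(=O)N1[C@@H](Cc2ccccc2)COC1=O
F11 | step 8 | (3R,12E)-3-hydroxy-6-oxodocos-12-ene-10,21-diynoic acid | C#CCCCCCCC/C=C/C#CCCCC(=O)CC[C@@H](O)CC(=O)O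
F12 | step 7 | (10E)-1-[(tert-butyldimethylsilyl)oxy]icos-10-ene-8,19-diyn-4-one | C#CCCCCCCC/C=C/C#CCCCC(=O)CCCO[Si](C)(C)C(C)(C)C
F13 | step 7 | (10E)-1-hydroxyicos-10-ene-8,19-diyn-4-one | C#CCCCCCCC/C=C/C#CCCCC(=O)CCCO
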